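**Retrosynthetic overview**

1. Ring B of the target (C1–C2–C3–C4–C5–C9) is read as the ring of benzoic acid, and the carboxyl carbon as C8. A Rieske arene dioxygenase dihydroxylates benzoate at the ipso and ortho carbons, which sets the quaternary carbinol C1 in its final absolute configuration and places a carbinol at C9.
2. The two cis hydroxyls (O1, O9) relay the stereochemistry to C2, C3 and C4 through a double hydroxyl-directed epoxidation of the diene; the C9 carbinol is later oxidised to the C9 ketone.
3. C8 (ester, then aldehyde) is extended to the C8–C7–C6 amino-acid arm by Horner–Wadsworth–Emmons olefination and catalyst-controlled hydrogenation (C7).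
4. Key disconnection, the C5–C6 bond: SmI2 opens the C4–C5 epoxide of the C9 ketone at C5, and the samarium enolate closes ring A (C1–C8–C7–C6–C5–C9) onto the C6 aldehyde. One operation gives the bicyclo[3.3.1]nonan-9-one, reveals C4–OH, and sets C5 and C6, with the C2–C3 epoxide untouched.
5. Ring order: B (from the arene, step 1), then A (step 10). The (E)-7-oxododec-2-enoyl chain (Grignard addition, cross-metathesis) is attached last by N-acylation.

Key step: step 10

Assumption: the whole-cell biocatalyst (Cupriavidus necator B9, a benzoate-dioxygenase strain with blocked diol dehydrogenase) is treated as a reagent; benzoic acid is the commercial starting material.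

Convention: isariotin numbering is used for all intermediates (C1 = C(OH) bridgehead, C2/C3 = epoxide, C4 = CHOH, C5 = CH bridgehead, C6 = CHOH, C7 = CHN, C8 = CH2, C9 = C=O); β is the face of ring B that carries O1, and C8 lies on the α-face.

**Route**

Step 1
Reactants: 1 benzoic acid
Product: 2 (1S,2R)-1,2-dihydroxycyclohexa-3,5-diene-1-carboxylic acid
Conditions: whole cells of Cupriavidus necator B9, fructose, mineral medium pH 7, air, 30 °C; then pH 3, 0 °C, EtOAc extraction
Reagents that add atoms: dioxygen, O=O
Why: Benzoate 1,2-dioxygenase, a Rieske non-heme iron arene dioxygenase, performs an NADH-dependent cis-dihydroxylation at the ipso and ortho carbons, a dearomatisation no small reagent achieves; the active site sets both carbinol centres, and the (1S) centre is C1 of the target in its final configuration.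

Step 2
Reactants: 2 (1S,2R)-1,2-dihydroxycyclohexa-3,5-diene-1-carboxylic acid
Product: 3 methyl (1S,2R)-1,2-dihydroxycyclohexa-3,5-diene-1-carboxylate
Conditions: TMSCHN2, toluene/MeOH 3:1, 0 °C
Reagents that add atoms: (trimethylsilyl)diazomethane, C[Si](C)(C)C=[N+]=[N-]
Why: O-Methylation of the carboxylic acid by the diazoalkane runs under neutral conditions, which avoids acid-promoted dehydrative rearomatisation of the dienediol; no stereocentre is touched.

Step 3
Reactants: 3 methyl (1S,2R)-1,2-dihydroxycyclohexa-3,5-diene-1-carboxylate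
Product: 4 methyl 2β,3β:4β,5β-diepoxy-1β,9β-dihydroxycyclohexane-1-carboxylate
Conditions: VO(acac)2 (10 mol %), t-BuOOH (3 equiv, decane), CH2Cl2, 4 Å MS, 0 °C → rt
Reagents that add atoms: tert-butyl hydroperoxide, CC(C)(C)OO
Why: In this vanadium-catalysed hydroxyl-directed epoxidation each alkene is allylic to one β-hydroxyl (C2=C3 to O1, C4=C5 to O9) and homoallylic to the other, so the vanadate ester should deliver oxygen to the β-face of both alkenes and set C2, C3, C4 and (temporarily) C5.

Step 4
Reactants: 4 methyl 2β,3β:4β,5β-diepoxy-1β,9β-dihydroxycyclohexane-1-carboxylate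
Product: 6 methyl 2β,3β:4β,5β-diepoxy-1β-(triethylsilyloxy)-9β-(trimethylsilyloxy)cyclohexane-1-carboxylate, via 9-O-trimethylsilyl ether 5 (not isolated)
Conditions: TMSCl (1.05 equiv), imidazole, CH2Cl2, −20 °C; then TESOTf (1.5 equiv), 2,6-lutidine, −78 → 0 °C
Reagents that add atoms: chlorotrimethylsilane, C[Si](C)(C)Cl; triethylsilyl trifluoromethanesulfonate, CC[Si](CC)(CC)OS(=O)(=O)C(F)(F)F
Why: Site-selective silylation relies on the secondary C9–OH reacting with the chlorosilane far faster than the tertiary α-hydroxy ester, which needs the silyl triflate; this gives an acid-labile TMS ether at O9 and a more robust TES ether at O1, and the cis epoxy alcohols cannot undergo Payne rearrangement.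

Step 5
Reactants: 6 methyl 2β,3β:4β,5β-diepoxy-1β-(triethylsilyloxy)-9β-(trimethylsilyloxy)cyclohexane-1-carboxylate
Product: 7 2β,3β:4β,5β-diepoxy-1β-(triethylsilyloxy)-9β-(trimethylsilyloxy)cyclohexane-1-carbaldehyde
Conditions: DIBAL-H (1.2 equiv), CH2Cl2, −78 °C; MeOH, Rochelle salt
Reagents that add atoms: none
Why: Partial reduction of the ester should stop at the aldehyde because the α-silyloxy group stabilises the tetrahedral aluminate until work-up at −78 °C; the aldehyde (C8) has no α-hydrogen and cannot epimerise.

Step 6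
Reactants: 7 2β,3β:4β,5β-diepoxy-1β-(triethylsilyloxy)-9β-(trimethylsilyloxy)cyclohexane-1-carbaldehyde; 8 methyl 2-(benzyloxycarbonylamino)-2-(dimethoxyphosphoryl)acetate (commercial)
Product: 9 methyl (Z)-2-(benzyloxycarbonylamino)-3-[2β,3β:4β,5β-diepoxy-1β-(triethylsilyloxy)-9β-(trimethylsilyloxy)cyclohexyl]acrylate
Conditions: DBU, CH2Cl2, 0 °C → rt
Reagents that add atoms: none
Why: Horner–Wadsworth–Emmons olefination with the phosphonoglycinate forms the C8=C7 bond and typically gives the (Z)-dehydroamino ester, the geometry needed for the hydrogenation; the non-enolisable aldehyde tolerates the amidine base.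

Step 7
Reactants: 9 methyl (Z)-2-(benzyloxycarbonylamino)-3-[2β,3β:4β,5β-diepoxy-1β-(triethylsilyloxy)-9β-(trimethylsilyloxy)cyclohexyl]acrylate
Product: 10 methyl (S)-2-(benzyloxycarbonylamino)-3-[2β,3β:4β,5β-diepoxy-1β-(triethylsilyloxy)-9β-(trimethylsilyloxy)cyclohexyl]propanoate
Conditions: [Rh(cod)((S,S)-Et-DuPhos)]OTf (2 mol %), H2 (6 bar), THF, rt
Reagents that add atoms: none
Why: Rh(I)-bisphospholane asymmetric hydrogenation of a chelating (Z)-α-(acylamino)acrylate is catalyst-controlled, and the (S,S)-ligand should give the (S) (L-type) configuration at C7; epoxides, silyl ethers and the benzyl carbamate are inert, and no other alkene is left in the substrate.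

Step 8
Reactants: 10 methyl (S)-2-(benzyloxycarbonylamino)-3-[2β,3β:4β,5β-diepoxy-1β-(triethylsilyloxy)-9β-(trimethylsilyloxy)cyclohexyl]propanoate
Product: 12 benzyl N-[(S)-1-hydroxy-3-[2β,3β:4β,5β-diepoxy-9β-hydroxy-1β-(triethylsilyloxy)cyclohexyl]propan-2-yl]carbamate, via 9-O-trimethylsilyl amino alcohol 11 (not isolated)
Conditions: LiBH4 (2 equiv), THF, 0 °C → rt; then 10 % aq. citric acid/MeOH, 0 °C
Reagents that add atoms: none
Why: Borohydride reduction of the ester to the primary alcohol (C6) spares the carbamate, epoxides and silyl ethers, and the mild acidic methanolysis that follows should cleave only the secondary TMS ether at O9 and leave the tertiary TES ether at O1.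

Step 9
Reactants: 12 benzyl N-[(S)-1-hydroxy-3-[2β,3β:4β,5β-diepoxy-9β-hydroxy-1β-(triethylsilyloxy)cyclohexyl]propan-2-yl]carbamate
Product: 13 benzyl N-[(S)-1-oxo-3-[2β,3β:4β,5β-diepoxy-9-oxo-1β-(triethylsilyloxy)cyclohexyl]propan-2-yl]carbamate
Conditions: (COCl)2, DMSO, CH2Cl2, −78 °C; then i-Pr2NEt, −78 → −40 °C; used crude
Reagents that add atoms: none
Why: In this double Swern oxidation both hydroxyls are activated as alkoxysulfonium ions before base is added, so the C6 aldehyde and C9 ketone form together and the δ-hydroxy aldehyde cannot divert through a lactol to a lactone; the low temperature and hindered amine should preserve the labile α-amino aldehyde centre C7.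

Step 10
Reactants: 13 benzyl N-[(S)-1-oxo-3-[2β,3β:4β,5β-diepoxy-9-oxo-1β-(triethylsilyloxy)cyclohexyl]propan-2-yl]carbamate
Product: 15 (1S,2S,3S,4S,5S,6R,7S)-7-(benzyloxycarbonylamino)-2,3-epoxy-4,6-dihydroxy-1-(triethylsilyloxy)bicyclo[3.3.1]nonan-9-one, via samarium(III) enolate 14 (not isolated)
Conditions: SmI2 (2.2 equiv, 0.1 M in THF), THF, −78 °C; then pH 7 phosphate buffer
Reagents that add atoms: none
Why: Electron transfer from SmI2 to the C9 ketone gives a ketyl that opens the C4–C5 epoxide at the α-carbon (C5–O cleavage), and a second electron gives the samarium(III) enolate/C4-alkoxide 14, whose C5 adds to the tethered C6 aldehyde. The closest known reaction types are the SmI2 reduction of α,β-epoxy ketones to β-hydroxy ketones and the samarium-Reformatsky-type intramolecular aldol addition of reductively generated samarium enolates. Ring A is closed through the C5–C6 bond in a 6-(enolendo)-exo-trig aldol closure, which completes the bicyclo[3.3.1]nonan-9-one. C4 keeps its β-oxygen because the C4–O bond is never broken; C5 is fixed by the tether, since the new bond can only form on the α-face next to the axial C8 arm (1,3-diaxial bridging); C6 should be set by a closed, samarium-chelated Zimmerman–Traxler-type transition state in which enolate and aldehyde oxygens share the metal, placing O6 syn-clinal to the C9 carbonyl (exo, 6R) with the C7 carbamate equatorial. The step needs reduction of the epoxy ketone before the aldehyde (α-oxygenated ketones accept electrons far faster than unactivated aldehydes at −78 °C without HMPA), cleavage of the strained, well-aligned C5–O bond rather than the C1–OSiEt3 bond (near the carbonyl plane, poor leaving group), and C–C bond formation before protonation (no protic additive, six-membered intramolecular closure). Once formed, the β-hydroxy ketone cannot dehydrate or enolise because C5 is a bridgehead, so the adduct should survive work-up.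

Step 11
Reactants: 15 (1S,2S,3S,4S,5S,6R,7S)-7-(benzyloxycarbonylamino)-2,3-epoxy-4,6-dihydroxy-1-(triethylsilyloxy)bicyclo[3.3.1]nonan-9-one
Product: 16 (1S,2S,3S,4S,5S,6R,7S)-7-(benzyloxycarbonylamino)-2,3-epoxy-1,4,6-trihydroxybicyclo[3.3.1]nonan-9-one
Conditions: HF·pyridine, pyridine, THF, 0 °C → rt
Reagents that add atoms: none
Why: Buffered fluoride desilylation removes the tertiary TES ether without base, so retro-aldol cleavage is avoided, and the epoxide, flanked by two oxygenated carbons, should resist acid-induced opening.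

Step 12
Reactants: 16 (1S,2S,3S,4S,5S,6R,7S)-7-(benzyloxycarbonylamino)-2,3-epoxy-1,4,6-trihydroxybicyclo[3.3.1]nonan-9-one
Product: 17 (1S,2S,3S,4S,5S,6R,7S)-7-amino-2,3-epoxy-1,4,6-trihydroxybicyclo[3.3.1]nonan-9-one
Conditions: H2 (1 atm), 10 % Pd/C, EtOAc/EtOH, rt
Reagents that add atoms: none
Why: Hydrogenolysis of the benzyl carbamate over palladium gives the amine after loss of CO2; the non-benzylic, non-allylic epoxide and the hindered bridging ketone are not reduced under these conditions.

Step 13
Reactants: 18 hex-5-enenitrile; 19 n-pentylmagnesium bromide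
Product: 21 undec-1-en-6-one, via N-bromomagnesio ketimine 20 (not isolated)
Conditions: Et2O, 0 °C → reflux; then 1 M HCl, rt
Reagents that add atoms: water, O
Why: Grignard addition to the nitrile stops at the metallo-ketimine, which cannot add a second equivalent and is hydrolysed to the ketone on acidic work-up.

Step 14
Reactants: 21 undec-1-en-6-one; 22 acrylic acid
Product: 23 (E)-7-oxododec-2-enoic acid
Conditions: Hoveyda–Grubbs 2nd-generation catalyst (3 mol %), CH2Cl2, 40 °C
Reagents that add atoms: none
Why: Olefin cross-metathesis between a terminal alkene and an acrylate-type partner with a Ru–NHC catalyst is selective for the cross product and for the (E)-enoic acid; the ketone is tolerated.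

Step 15
Reactants: 17 (1S,2S,3S,4S,5S,6R,7S)-7-amino-2,3-epoxy-1,4,6-trihydroxybicyclo[3.3.1]nonan-9-one; 23 (E)-7-oxododec-2-enoic acid
Product: 25 target, via benzotriazol-1-yl ester 24 (not isolated)
Conditions: EDC·HCl, HOBt, i-Pr2NEt, DMF, 0 °C → rt
Reagents that add atoms: none
Why: Carbodiimide/HOBt amide coupling should acylate the primary amine chemoselectively, because the benzotriazolyl ester is too mild an acyl donor to esterify the two secondary and one tertiary hydroxyls.

**Compound list**

1 | benzoic acid | OC(=O)c1ccccc1 | starting material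
2 | (1S,2R)-1,2-dihydroxycyclohexa-3,5-diene-1-carboxylic acid | OC(=O)[C@]1(O)C=CC=C[C@H]1O | intermediate
3 | methyl (1S,2R)-1,2-dihydroxycyclohexa-3,5-diene-1-carboxylate | COC(=O)[C@]1(O)C=CC=C[C@H]1O | intermediate
4 | methyl 2β,3β:4β,5β-diepoxy-1β,9β-dihydroxycyclohexane-1-carboxylate (both hydroxyls and both epoxide oxygens on the face opposite to C8) | COC(=O)[C@]1(O)[C@H]2O[C@H]2[C@H]3O[C@H]3[C@H]1O | intermediate
5 | 9-O-trimethylsilyl ether of 4 (O1–H free) | COC(=O)[C@]1(O)[C@H]2O[C@H]2[C@H]3O[C@H]3[C@H]1O[Si](C)(C)C | intermediate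
6 | methyl 2β,3β:4β,5β-diepoxy-1β-(triethylsilyloxy)-9β-(trimethylsilyloxy)cyclohexane-1-carboxylate | COC(=O)[C@]1(O[Si](CC)(CC)CC)[C@H]2O[C@H]2[C@H]3O[C@H]3[C@H]1O[Si](C)(C)C | intermediate
7 | 2β,3β:4β,5β-diepoxy-1β-(triethylsilyloxy)-9β-(trimethylsilyloxy)cyclohexane-1-carbaldehyde (aldehyde carbon = C8) | O=C[C@]1(O[Si](CC)(CC)CC)[C@H]2O[C@H]2[C@H]3O[C@H]3[C@H]1O[Si](C)(C)C | intermediate
8 | methyl 2-(benzyloxycarbonylamino)-2-(dimethoxyphosphoryl)acetate | COC(=O)C(NC(=O)OCc1ccccc1)P(=O)(OC)OC | starting material
9 | methyl (Z)-2-(benzyloxycarbonylamino)-3-[2β,3β:4β,5β-diepoxy-1β-(triethylsilyloxy)-9β-(trimethylsilyloxy)cyclohexyl]acrylate | COC(=O)/C(NC(=O)OCc1ccccc1)=C/[C@]2(O[Si](CC)(CC)CC)[C@H]3O[C@H]3[C@H]4O[C@H]4[C@H]2O[Si](C)(C)C | intermediate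
10 | methyl (S)-2-(benzyloxycarbonylamino)-3-[2β,3β:4β,5β-diepoxy-1β-(triethylsilyloxy)-9β-(trimethylsilyloxy)cyclohexyl]propanoate | COC(=O)[C@@H](NC(=O)OCc1ccccc1)C[C@]2(O[Si](CC)(CC)CC)[C@H]3O[C@H]3[C@H]4O[C@H]4[C@H]2O[Si](C)(C)C | intermediate
11 | benzyl N-[(S)-1-hydroxy-3-[2β,3β:4β,5β-diepoxy-1β-(triethylsilyloxy)-9β-(trimethylsilyloxy)cyclohexyl]propan-2-yl]carbamate | OC[C@@H](NC(=O)OCc1ccccc1)C[C@]2(O[Si](CC)(CC)CC)[C@H]3O[C@H]3[C@H]4O[C@H]4[C@H]2O[Si](C)(C)C | intermediate
12 | benzyl N-[(S)-1-hydroxy-3-[2β,3β:4β,5β-diepoxy-9β-hydroxy-1β-(triethylsilyloxy)cyclohexyl]propan-2-yl]carbamate | OC[C@@H](NC(=O)OCc1ccccc1)C[C@]2(O[Si](CC)(CC)CC)[C@H]3O[C@H]3[C@H]4O[C@H]4[C@H]2O | intermediate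
13 | benzyl N-[(S)-1-oxo-3-[2β,3β:4β,5β-diepoxy-9-oxo-1β-(triethylsilyloxy)cyclohexyl]propan-2-yl]carbamate | O=C[C@@H](NC(=O)OCc1ccccc1)C[C@]2(O[Si](CC)(CC)CC)[C@H]3O[C@H]3[C@H]4O[C@H]4C2=O | intermediate
14 | bis(diiodosamarium) C9-enolate/C4-alkoxide formed from 13 by epoxide opening | O=C[C@@H](NC(=O)OCc1ccccc1)C[C@]2(O[Si](CC)(CC)CC)[C@H]3O[C@H]3[C@@H](O[Sm](I)I)C=C2O[Sm](I)I | intermediate
15 | (1S,2S,3S,4S,5S,6R,7S)-7-(benzyloxycarbonylamino)-2,3-epoxy-4,6-dihydroxy-1-(triethylsilyloxy)bicyclo[3.3.1]nonan-9-one (isariotin numbering) | O=C(OCc1ccccc1)N[C@H]2C[C@]3(O[Si](CC)(CC)CC)[C@H]4O[C@H]4[C@@H](O)[C@H]([C@H]2O)C3=O | intermediate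
16 | (1S,2S,3S,4S,5S,6R,7S)-7-(benzyloxycarbonylamino)-2,3-epoxy-1,4,6-trihydroxybicyclo[3.3.1]nonan-9-one | O=C(OCc1ccccc1)N[C@H]2C[C@]3(O)[C@H]4O[C@H]4[C@@H](O)[C@H]([C@H]2O)C3=O | intermediate
17 | (1S,2S,3S,4S,5S,6R,7S)-7-amino-2,3-epoxy-1,4,6-trihydroxybicyclo[3.3.1]nonan-9-one | N[C@H]1C[C@]2(O)[C@H]3O[C@H]3[C@@H](O)[C@H]([C@H]1O)C2=O | intermediate
18 | hex-5-enenitrile | C=CCCCC#N | starting material
19 | n-pentylmagnesium bromide | CCCCC[Mg]Br | starting material
20 | N-bromomagnesio undec-1-en-6-imine | CCCCCC(=N[Mg]Br)CCCC=C | intermediate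
21 | undec-1-en-6-one | CCCCCC(=O)CCCC=C | intermediate
22 | acrylic acid | C=CC(=O)O | starting material
23 | (E)-7-oxododec-2-enoic acid | CCCCCC(=O)CCC/C=C/C(=O)O | intermediate
24 | benzotriazol-1-yl (E)-7-oxododec-2-enoate | CCCCCC(=O)CCC/C=C/C(=O)On1nnc2ccccc12 | intermediate
25 | target | CCCCCC(=O)CCC/C=C/C(=O)N[C@H]1C[C@@]2(O)C(=O)[C@H]([C@H](O)[C@@H]3O[C@@H]32)[C@H]1O | target

**Step count**

Total step count: 15. Longest linear sequence: 13 (steps 1–12 and 15, from benzoic acid); steps 13–14 make the side-chain acid in a separate branch.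

**Steps most likely to fail**

Step 10 (key step). The samarium enolate may be quenched by proton transfer (carbamate N–H, adventitious water) before the C5–C6 bond forms, electron transfer to the aldehyde may open a pinacol-type ketyl coupling, or the aldehyde may be attacked through a non-chelated transition state and give the wrong C6 face. The fallback sets out from 13 and separates the two events. Reduction with SmI2 in THF/MeOH at −90 °C deliberately protonates the enolate and should give the uncyclised β-hydroxy keto aldehyde F1. F1 is then deprotonated with LiHMDS (3.1 equiv, THF, −78 °C) at O4, at the carbamate nitrogen and at C5, the only enolisable position of the ketone; the nitrogen anion shields C7–H. The lithium enolate should close ring A by a lithium-chelated intramolecular aldol addition, and the route is rejoined at 15.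

Step 3. After the first oxygen transfer the remaining alkene is a deactivated vinyl epoxide, so the second epoxidation may stall, or the Lewis-acidic vanadium may open the allylic epoxide. The fallback sets out from 3. Buffered peracid epoxidation (m-CPBA, NaHCO3, CH2Cl2, 0 °C, hydrogen-bond directed) should give the mono-epoxide methyl 4β,5β-epoxy-1β,9β-dihydroxycyclohex-2-ene-1-carboxylate F2, assuming the peracid attacks the alkene remote from the ester-bearing carbon. The second alkene is then converted without any directing effect: NBS in THF/H2O at 0 °C (bromonium ion on the open α-face, water at C3 from the β-face) should give the bromohydrin methyl 2α-bromo-4β,5β-epoxy-1β,3β,9β-trihydroxycyclohexane-1-carboxylate F3. K2CO3 in MeOH at 0 °C closes the β-epoxide by intramolecular SN2 displacement, and the route is rejoined at 4; either regioisomer of the bromohydrin would close to the same epoxide.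

Step 6. Addition of the stabilised phosphonate anion to the neopentyl-type aldehyde may be too slow, with silyl migration or decomposition on long exposure to the amidine base. The fallback sets out from 7. Aldol addition of the dilithio derivative of methyl N-(benzyloxycarbonyl)glycinate (LDA, 2.1 equiv, THF, −78 °C), a smaller and far more reactive nucleophile, should give the β-hydroxy-α-amino ester F4 as a mixture of epimers at C7 and C8; both centres are erased in the next operation. Mesylation and E1cB elimination (MsCl, Et3N; then DBU, CH2Cl2) should give the (Z)-dehydroamino ester, and the route is rejoined at 9.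

**Further compounds**

F1 | step 10 | benzyl N-[(S)-1-oxo-3-[2β,3β-epoxy-4β-hydroxy-9-oxo-1β-(triethylsilyloxy)cyclohexyl]propan-2-yl]carbamate | O=C[C@@H](NC(=O)OCc1ccccc1)C[C@]2(O[Si](CC)(CC)CC)[C@H]3O[C@H]3[C@@H](O)CC2=O
F2 | step 3 | methyl 4β,5β-epoxy-1β,9β-dihydroxycyclohex-2-ene-1-carboxylate | COC(=O)[C@]1(O)C=C[C@H]2O[C@H]2[C@H]1O
F3 | step 3 | methyl 2α-bromo-4β,5β-epoxy-1β,3β,9β-trihydroxycyclohexane-1-carboxylate | COC(=O)[C@]1(O)[C@H](Br)[C@@H](O)[C@H]2O[C@H]2[C@H]1O
F4 | step 6 | methyl 2-(benzyloxycarbonylamino)-3-hydroxy-3-[2β,3β:4β,5β-diepoxy-1β-(triethylsilyloxy)-9β-(trimethylsilyloxy)cyclohexyl]propanoate (epimer mixture at C7 and C8) | COC(=O)C(NC(=O)OCc1ccccc1)C(O)[C@]2(O[Si](CC)(CC)CC)[C@H]3O[C@H]3[C@H]4O[C@H]4[C@H]2O[Si](C)(C)C
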